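**Plan**

1. Numbering: lactone O1, C2 (C=O), C3 (OH), C4 (carries ring A, the 4-hydroxyphenyl), C5 (the stereocentre, carries the benzyl group of ring B, the 4-hydroxy-3-prenylphenyl; prenyl = 3-methylbut-2-enyl).
2. Cuts: first the three O-protecting bonds (two aryl O–Si, one C3 O–CH3); then O1–C5 and C4–ring A together, which opens the butenolide to an axially chiral 2-methoxy-2,3-allenoic acid and a 4-silyloxyiodobenzene; then the allene C=C next to the carboxyl (ketene + α-methoxy phosphorus ylide) and the aryl–prenyl bond.
3. Enabling feature: C5 is the oxygen-bearing allylic carbon of the C3=C4 alkene, C4 holds ring A and C3 holds oxygen. This is the pattern left when a carboxylate oxygen and an aryl group add across the remote double bond of a 2-alkoxy-2,3-allenoic acid.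
4. Forward order: ring B is iodinated, silylated and prenylated; its propanoate chain is lengthened to the allenoate; the lactone, the only ring made, closes in the same step that attaches ring A; two deprotections finish.
5. Stereochemistry: the allene axis is secured by classical resolution of the racemic acid and is converted into (R)-C5 by the geometry of the ring closure; nothing afterwards touches C5.

Key step: step 11

Assumption: the hand of 1-phenylethylamine that crystallises with the (Sa) acid in the salt screen is used in step 9, and the axial configuration is confirmed by vibrational circular dichroism before step 11.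

**Route**

Step 1
Reactants: 1 methyl 3-(4-hydroxyphenyl)propanoate
Product: 2 methyl 3-(4-hydroxy-3-iodophenyl)propanoate
Conditions: NIS (1.05 equiv), CF3CO2H (10 mol %), MeCN, 0 °C → rt
Reagents that add atoms: N-iodosuccinimide, O=C1CCC(=O)N1I
Why: Electrophilic aromatic iodination; the para position is blocked, so the iodonium equivalent enters ortho to the hydroxyl, and one equivalent of reagent limits di-iodination.

Step 2
Reactants: 2 methyl 3-(4-hydroxy-3-iodophenyl)propanoate
Product: 3 methyl 3-[3-iodo-4-(triisopropylsilyloxy)phenyl]propanoate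
Conditions: i-Pr3SiCl (1.2 equiv), imidazole (2.5 equiv), DMF, rt
Reagents that add atoms: chlorotriisopropylsilane, CC(C)[Si](Cl)(C(C)C)C(C)C
Why: Imidazole-promoted silylation of the phenol; the triisopropylsilyl ether is chosen because it should survive the arylmagnesium step and both later hydroxide hydrolyses, which a tert-butyldimethylsilyl aryl ether would not.

Step 3
Reactants: 3 methyl 3-[3-iodo-4-(triisopropylsilyloxy)phenyl]propanoate
Product: 5 methyl 3-[3-(3-methylbut-2-enyl)-4-(triisopropylsilyloxy)phenyl]propanoate, via arylmagnesium chloride 4 (not isolated)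
Conditions: i-PrMgCl·LiCl (1.1 equiv), THF, −20 °C; then CuBr·SMe2 (10 mol %), prenyl bromide (1.5 equiv), −20 → 0 °C
Reagents that add atoms: 1-bromo-3-methylbut-2-ene (prenyl bromide), CC(C)=CCBr
Why: Iodine–magnesium exchange is fast at −20 °C, where the methyl ester is not attacked, and the arylmagnesium 4 then undergoes copper-catalysed allylic substitution at the unhindered CH2 of prenyl bromide (SN2 mode) to give the linear prenyl arene.

Step 4
Reactants: 5 methyl 3-[3-(3-methylbut-2-enyl)-4-(triisopropylsilyloxy)phenyl]propanoate
Product: 6 3-[3-(3-methylbut-2-enyl)-4-(triisopropylsilyloxy)phenyl]propanoic acid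
Conditions: LiOH·H2O (2 equiv), THF/MeOH/H2O, 0 °C → rt; then cold 0.5 M HCl to pH 3
Reagents that add atoms: lithium hydroxide (supplies the acid OH oxygen), [Li+].[OH-]
Why: Saponification of an unhindered methyl ester proceeds under mild conditions that the bulky aryl triisopropylsilyl ether, shielded further by the ortho prenyl group, and the alkene should tolerate.

Step 5
Reactants: 7 methyl methoxyacetate
Product: 8 methyl 2-bromo-2-methoxyacetate (racemic)
Conditions: NBS (1.05 equiv), AIBN (cat.), PhCF3, 80 °C
Reagents that add atoms: N-bromosuccinimide, O=C1CCC(=O)N1Br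
Why: Wohl–Ziegler radical bromination selects the only captodatively stabilised C–H, the one flanked by the ether oxygen and the ester.

Step 6
Reactants: 8 methyl 2-bromo-2-methoxyacetate
Product: 9 (1,2-dimethoxy-2-oxoethyl)triphenylphosphonium bromide (racemic)
Conditions: PPh3 (1.0 equiv), toluene, rt, salt filtered
Reagents that add atoms: triphenylphosphine, c1ccc(cc1)P(c1ccccc1)c1ccccc1
Why: Quaternisation of the phosphine by a highly reactive α-bromo ether (oxocarbenium-assisted substitution), the salt separating from toluene.

Step 7
Reactants: 6 3-[3-(3-methylbut-2-enyl)-4-(triisopropylsilyloxy)phenyl]propanoic acid; 9 (1,2-dimethoxy-2-oxoethyl)triphenylphosphonium bromide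
Product: 13 racemic methyl 2-methoxy-5-[3-(3-methylbut-2-enyl)-4-(triisopropylsilyloxy)phenyl]penta-2,3-dienoate, via acid chloride 10 (not isolated), via phosphorus ylide 11 (not isolated), via ketene 12 (not isolated)
Conditions: 6, (COCl)2 (1.2 equiv), DMF (cat.), CH2Cl2, 0 °C → rt, evaporate; 9, Et3N (2.3 equiv), CH2Cl2, 0 °C, crude chloride added over 1 h, → rt
Reagents that add atoms: none
Why: Triethylamine dehydrochlorinates acid chloride 10 to the monosubstituted ketene 12 and deprotonates salt 9 to the ester-stabilised ylide 11, and Wittig olefination of the ketene C=O by 11 gives the 2-methoxy-2,3-allenoate, necessarily racemic about the new axis, while slow addition keeps the ketene too dilute to dimerise.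

Step 8
Reactants: 13 racemic methyl 2-methoxy-5-[3-(3-methylbut-2-enyl)-4-(triisopropylsilyloxy)phenyl]penta-2,3-dienoate
Product: 14 racemic 2-methoxy-5-[3-(3-methylbut-2-enyl)-4-(triisopropylsilyloxy)phenyl]penta-2,3-dienoic acid
Conditions: LiOH·H2O (1.5 equiv), THF/H2O, 0 °C; then cold 0.5 M HCl to pH 3–4, extracted at once
Reagents that add atoms: lithium hydroxide (supplies the acid OH oxygen), [Li+].[OH-]
Why: Saponification of the methyl ester; once the carboxylate has formed the allene is no longer activated toward γ-deprotonation, so isomerisation to the conjugated dienoate should not occur at 0 °C, and brief cold acidification spares the allenyl ether.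

Step 9
Reactants: 14 racemic 2-methoxy-5-[3-(3-methylbut-2-enyl)-4-(triisopropylsilyloxy)phenyl]penta-2,3-dienoic acid
Product: 15 1-phenylethylammonium (Sa)-2-methoxy-5-[3-(3-methylbut-2-enyl)-4-(triisopropylsilyloxy)phenyl]penta-2,3-dienoate
Conditions: 1-phenylethylamine (1.0 equiv; enantiomer chosen for the drawn axial configuration), EtOAc/hexane, 50 → 0 °C, recrystallised to constant rotation
Reagents that add atoms: 1-phenylethylamine, CC(N)c1ccccc1
Why: Classical resolution; the two diastereomeric ammonium carboxylates differ in solubility and repeated crystallisation should leave the salt of the (Sa) acid, the configurationally stable allene axis being sorted and not created.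

Step 10
Reactants: 15 1-phenylethylammonium (Sa)-2-methoxy-5-[3-(3-methylbut-2-enyl)-4-(triisopropylsilyloxy)phenyl]penta-2,3-dienoate
Product: 16 (Sa)-2-methoxy-5-[3-(3-methylbut-2-enyl)-4-(triisopropylsilyloxy)phenyl]penta-2,3-dienoic acid (P helicity; drawn with CO2H up and OMe down in the paper plane on the left allene carbon, the right allene carbon carries H toward the viewer and the CH2Ar group away)
Conditions: cold 0.5 M HCl, Et2O, 0 °C
Reagents that add atoms: none
Why: Acid–base partition protonates the carboxylate and leaves the ammonium chloride in water, and cold dilute acid with brief contact touches neither the allenyl ether nor the axis.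

Step 11
Reactants: 16 (Sa)-2-methoxy-5-[3-(3-methylbut-2-enyl)-4-(triisopropylsilyloxy)phenyl]penta-2,3-dienoic acid; 17 tert-butyl(4-iodophenoxy)dimethylsilane
Product: 18 (R)-4-[4-(tert-butyldimethylsilyloxy)phenyl]-3-methoxy-5-[3-(3-methylbut-2-enyl)-4-(triisopropylsilyloxy)benzyl]furan-2(5H)-one
Conditions: Pd(PPh3)4 (5 mol %), Ag2CO3 (10 mol %), i-Pr2NEt (2 equiv), 17 (1.2 equiv), MeCN, 70 °C
Reagents that add atoms: none
Why: Oxidative addition of 17 to zerovalent palladium gives ArPdI(PPh3)2 (divalent palladium); after iodide abstraction by the silver salt it binds the remote C=C of the allenoate (central carbon and CH terminus) on the face away from the carboxylate, the carboxylate oxygen adds to the CH terminus anti to palladium, and reductive elimination from the 4-palladated furanone forms C4–ring A and returns zerovalent palladium. The closest known reaction type is the palladium/silver-cocatalysed coupling–cyclisation of 2,3-allenoic acids with aryl iodides to 4-aryl butenolides, used here on an acid whose C2 substituent is methoxy. The lactone ring closes by 5-endo-trig anti-oxypalladation, forming O1–C5, in the same catalytic cycle that forms C4–aryl. C5 is controlled by the allene axis (axial-to-central chirality transfer): the carboxylate lies in the plane of the remote π bond and can reach only one lobe of the CH terminus, so the (Sa) acid must give (R)-C5. The step needs oxypalladation to outrun carbopalladation to a π-allylpalladium species, which would erode the transfer; the in-plane carboxylate held as its ammonium salt, the unhindered CH terminus and the halide-free cationic palladium secure this, and the trisubstituted prenyl alkene and the aryl silyl ethers are spectators.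

Step 12
Reactants: 18 (R)-4-[4-(tert-butyldimethylsilyloxy)phenyl]-3-methoxy-5-[3-(3-methylbut-2-enyl)-4-(triisopropylsilyloxy)benzyl]furan-2(5H)-one
Product: 19 (R)-4-[4-(tert-butyldimethylsilyloxy)phenyl]-3-hydroxy-5-[3-(3-methylbut-2-enyl)-4-(triisopropylsilyloxy)benzyl]furan-2(5H)-one
Conditions: LiI (anhydrous, 6 equiv), EtOAc, reflux; then cold 0.5 M HCl
Reagents that add atoms: none
Why: Nucleophilic O-demethylation (SN2 at methyl, as in lithium iodide ester cleavage); lithium bridges the C2 carbonyl and the C3 ether oxygen, iodide removes the methyl group, the leaving group is the stabilised enolate of an isotetronic acid, and the non-basic medium should leave C5–H, the silyl ethers and the alkene alone.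

Step 13
Reactants: 19 (R)-4-[4-(tert-butyldimethylsilyloxy)phenyl]-3-hydroxy-5-[3-(3-methylbut-2-enyl)-4-(triisopropylsilyloxy)benzyl]furan-2(5H)-one
Product: 20 (R)-3-hydroxy-5-[4-hydroxy-3-(3-methylbut-2-enyl)benzyl]-4-(4-hydroxyphenyl)furan-2(5H)-one (CNP0382875.1)
Conditions: Bu4NF (2.5 equiv), AcOH (2.5 equiv), THF, 0 °C → rt
Reagents that add atoms: none
Why: Fluoride cleaves both aryl O–Si bonds, the acetic acid buffer keeps the medium near neutral so that C5–H of the butenolide is not removed, and the acidic C3 enol and the prenyl group are unaffected.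

**Compound list**

1 | methyl 3-(4-hydroxyphenyl)propanoate | COC(=O)CCc1ccc(O)cc1 | starting material
2 | methyl 3-(4-hydroxy-3-iodophenyl)propanoate | COC(=O)CCc1ccc(O)c(I)c1 | intermediate
3 | methyl 3-[3-iodo-4-(triisopropylsilyloxy)phenyl]propanoate | COC(=O)CCc1ccc(O[Si](C(C)C)(C(C)C)C(C)C)c(I)c1 | intermediate
4 | [5-(3-methoxy-3-oxopropyl)-2-(triisopropylsilyloxy)phenyl]magnesium chloride (formed in the flask) | COC(=O)CCc1ccc(O[Si](C(C)C)(C(C)C)C(C)C)c([Mg]Cl)c1 | intermediate
5 | methyl 3-[3-(3-methylbut-2-enyl)-4-(triisopropylsilyloxy)phenyl]propanoate | COC(=O)CCc1ccc(O[Si](C(C)C)(C(C)C)C(C)C)c(CC=C(C)C)c1 | intermediate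
6 | 3-[3-(3-methylbut-2-enyl)-4-(triisopropylsilyloxy)phenyl]propanoic acid | OC(=O)CCc1ccc(O[Si](C(C)C)(C(C)C)C(C)C)c(CC=C(C)C)c1 | intermediate
7 | methyl methoxyacetate | COCC(=O)OC | starting material
8 | methyl 2-bromo-2-methoxyacetate (racemic) | COC(Br)C(=O)OC | intermediate
9 | (1,2-dimethoxy-2-oxoethyl)triphenylphosphonium bromide (racemic) | COC(C(=O)OC)[P+](c1ccccc1)(c1ccccc1)c1ccccc1.[Br-] | intermediate
10 | 3-[3-(3-methylbut-2-enyl)-4-(triisopropylsilyloxy)phenyl]propanoyl chloride (formed in the flask) | ClC(=O)CCc1ccc(O[Si](C(C)C)(C(C)C)C(C)C)c(CC=C(C)C)c1 | intermediate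
11 | methyl 2-methoxy-2-(triphenylphosphoranylidene)acetate (formed in the flask) | COC(C(=O)OC)=P(c1ccccc1)(c1ccccc1)c1ccccc1 | intermediate
12 | 3-[3-(3-methylbut-2-enyl)-4-(triisopropylsilyloxy)phenyl]prop-1-en-1-one, the ketene (formed in the flask) | O=C=CCc1ccc(O[Si](C(C)C)(C(C)C)C(C)C)c(CC=C(C)C)c1 | intermediate
13 | racemic methyl 2-methoxy-5-[3-(3-methylbut-2-enyl)-4-(triisopropylsilyloxy)phenyl]penta-2,3-dienoate | COC(=O)C(OC)=C=CCc1ccc(O[Si](C(C)C)(C(C)C)C(C)C)c(CC=C(C)C)c1 | intermediate
14 | racemic 2-methoxy-5-[3-(3-methylbut-2-enyl)-4-(triisopropylsilyloxy)phenyl]penta-2,3-dienoic acid | OC(=O)C(OC)=C=CCc1ccc(O[Si](C(C)C)(C(C)C)C(C)C)c(CC=C(C)C)c1 | intermediate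
15 | 1-phenylethylammonium (Sa)-2-methoxy-5-[3-(3-methylbut-2-enyl)-4-(triisopropylsilyloxy)phenyl]penta-2,3-dienoate (the amine, a single enantiomer, is drawn without its configuration throughout) | [O-]C(=O)C(OC)=[C@]=C([H])Cc1ccc(O[Si](C(C)C)(C(C)C)C(C)C)c(CC=C(C)C)c1.CC([NH3+])c1ccccc1 | intermediate
16 | (Sa)-2-methoxy-5-[3-(3-methylbut-2-enyl)-4-(triisopropylsilyloxy)phenyl]penta-2,3-dienoic acid | OC(=O)C(OC)=[C@]=C([H])Cc1ccc(O[Si](C(C)C)(C(C)C)C(C)C)c(CC=C(C)C)c1 | intermediate
17 | tert-butyl(4-iodophenoxy)dimethylsilane | CC(C)(C)[Si](C)(C)Oc1ccc(I)cc1 | starting material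
18 | (R)-4-[4-(tert-butyldimethylsilyloxy)phenyl]-3-methoxy-5-[3-(3-methylbut-2-enyl)-4-(triisopropylsilyloxy)benzyl]furan-2(5H)-one | CC(C)=CCc1cc(C[C@H]2OC(=O)C(OC)=C2c2ccc(O[Si](C)(C)C(C)(C)C)cc2)ccc1O[Si](C(C)C)(C(C)C)C(C)C | intermediate
19 | (R)-4-[4-(tert-butyldimethylsilyloxy)phenyl]-3-hydroxy-5-[3-(3-methylbut-2-enyl)-4-(triisopropylsilyloxy)benzyl]furan-2(5H)-one | CC(C)=CCc1cc(C[C@H]2OC(=O)C(O)=C2c2ccc(O[Si](C)(C)C(C)(C)C)cc2)ccc1O[Si](C(C)C)(C(C)C)C(C)C | intermediate
20 | (R)-3-hydroxy-5-[4-hydroxy-3-(3-methylbut-2-enyl)benzyl]-4-(4-hydroxyphenyl)furan-2(5H)-one | CC(C)=CCc1cc(C[C@H]2OC(=O)C(O)=C2c2ccc(O)cc2)ccc1O | target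

**Step count**

Total: 13 steps. Longest linear sequence: 11 steps (steps 1–4 and 7–13); steps 5 and 6 form the short branch that joins at step 7.

**Steps most likely to fail**

Step 11. The axial-to-central transfer may be eroded if arylpalladium adds to the central allene carbon first and the resulting π-allylpalladium species equilibrates. The acid may also cycloisomerise under silver or palladium to the butenolide without aryl transfer. The electron-rich enol-ether double bond of the 2-methoxyallene may divert the arylpalladium species. The fallback sets out from 16 and separates ring closure from arylation. Iodolactonisation of 16 (I2, NaHCO3, MeCN/H2O, 0 °C) should give (R)-4-iodo-3-methoxy-5-[3-(3-methylbut-2-enyl)-4-(triisopropylsilyloxy)benzyl]furan-2(5H)-one F1, with C5 fixed by the same in-plane attack of the carboxylate on the iodonium-activated remote double bond. Suzuki–Miyaura coupling of F1 with [4-(tert-butyldimethylsilyloxy)phenyl]boronic acid (Pd(PPh3)4, K3PO4, dioxane/H2O, 60 °C) should then give 18, where the route is rejoined.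

Step 9. The two diastereomeric salts may co-crystallise or separate as an oil, so that crystallisation brings no enrichment, and material is lost with every recrystallisation. The fallback sets out from 14 and replaces crystallisation by chromatography. The racemic acid is separated by preparative supercritical-fluid chromatography on an amylose tris(3,5-dimethylphenylcarbamate) phase (CO2/MeOH), the (Sa) enantiomer being identified by vibrational circular dichroism. This delivers 16 directly, so that 15 and step 10 are bypassed; it makes no compound outside the list (none F0).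

Step 12. Displacement at the methyl group of a weakly activated enol ether may be slow. Forcing it may bring reversible opening of the lactone at C5 by iodide or loss of configuration at C5. The fallback sets out from 18, reverses the order of the two deprotections and changes the nucleophile class. Buffered fluoride (Bu4NF, AcOH, THF, 0 °C) should first give (R)-5-[4-hydroxy-3-(3-methylbut-2-enyl)benzyl]-4-(4-hydroxyphenyl)-3-methoxyfuran-2(5H)-one F2. Thiolate demethylation (NaSEt, DMF, 60–80 °C, then cold dilute HCl) is then run on the bis-phenoxide, whose electron-rich ring A lowers the acidity of C5–H, and should give 20 directly.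

**Further compounds**

F1 | step 11 | (R)-4-iodo-3-methoxy-5-[3-(3-methylbut-2-enyl)-4-(triisopropylsilyloxy)benzyl]furan-2(5H)-one | CC(C)=CCc1cc(C[C@H]2OC(=O)C(OC)=C2I)ccc1O[Si](C(C)C)(C(C)C)C(C)C
F0 | step 9 | none | none
F2 | step 12 | (R)-5-[4-hydroxy-3-(3-methylbut-2-enyl)benzyl]-4-(4-hydroxyphenyl)-3-methoxyfuran-2(5H)-one | CC(C)=CCc1cc(C[C@H]2OC(=O)C(OC)=C2c2ccc(O)cc2)ccc1O
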